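**Retrosynthetic overview**
- The target is a depside (ring A = acyl ring, ring B = benzoic acid ring). The last step frees the CO2H (benzyl ester) and the ring-A 2-OH (methyl ether ortho to the ester C=O) in one BCl3 operation.
- Key C–C disconnection: the ring-B aryl–pentyl bond, cut late on the intact depside, gives an aryl triflate and pentanal. The aldehyde carbon, natively an electrophile, is turned into a pentyl carbanion equivalent through its N–H hydrazone and joined to the electrophilic triflate carbon under nickel catalysis.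
- The triflate comes from a symmetric ring-B diol. Innate phenol reactivity (para-OH acylation, then monotriflation of one of two equivalent ortho-OH groups) replaces phenol protecting groups.
- The depside C–O bond comes from benzyl 2,4,6-trihydroxybenzoate and 2,4-dimethoxy-6-methylbenzoyl chloride.
- No ring is formed: both benzene rings are bought (2,4,6-trihydroxybenzoic acid and 2,4-dimethoxy-6-methylbenzoic acid).

Assumption: the target has no stereocentre and no stereogenic double bond, so it is achiral and "single enantiomer" needs no action.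

**Step 1**
Reactants: 1 2,4,6-trihydroxybenzoic acid (sold as the monohydrate)
Product: 2 benzyl 2,4,6-trihydroxybenzoate
Conditions: BnBr (1.05 equiv), KHCO3 (1.2 equiv), DMF, rt, 16 h
Reagents that add atoms: benzyl bromide, BrCc1ccccc1
Why: Carboxylate O-alkylation (SN2), in which KHCO3 ionises only the carboxylic acid so the phenols and ring carbons are not benzylated, and room temperature avoids decarboxylation of the acid.

**Step 2**
Reactants: 2 benzyl 2,4,6-trihydroxybenzoate; 3 2,4-dimethoxy-6-methylbenzoic acid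
Product: 5 benzyl 4-[(2,4-dimethoxy-6-methylbenzoyl)oxy]-2,6-dihydroxybenzoate, via 2,4-dimethoxy-6-methylbenzoyl chloride 4 (not isolated)
Conditions: 3, (COCl)2, DMF (cat.), CH2Cl2, rt, evaporate; then 2, Et3N (1.2 equiv), DMAP (10 mol%), CH2Cl2–THF, 0 °C → rt
Reagents that add atoms: none
Why: Acid chloride formation followed by DMAP-catalysed O-acylation, which goes once and at the 4-OH because that is the only phenol of 2 not hydrogen-bonded to the ester and is the most acidic and least hindered.

**Step 3**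
Reactants: 5 benzyl 4-[(2,4-dimethoxy-6-methylbenzoyl)oxy]-2,6-dihydroxybenzoate
Product: 6 benzyl 4-[(2,4-dimethoxy-6-methylbenzoyl)oxy]-2-hydroxy-6-[(trifluoromethanesulfonyl)oxy]benzoate
Conditions: Tf2O (1.05 equiv), pyridine (2.5 equiv), CH2Cl2, −40 → 0 °C
Reagents that add atoms: trifluoromethanesulfonic anhydride, O=S(=O)(OS(=O)(=O)C(F)(F)F)C(F)(F)F
Why: Phenol O-sulfonylation, selective for one of the two equivalent ring-B OH groups because only one can hold the strong hydrogen bond to the ester C=O, and the remaining chelated OH on the now electron-poor ring reacts much more slowly (ring A carries no free OH).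

**Step 4**
Reactants: 6 benzyl 4-[(2,4-dimethoxy-6-methylbenzoyl)oxy]-2-hydroxy-6-[(trifluoromethanesulfonyl)oxy]benzoate; 7 pentanal (2.5 equiv)
Product: 9 benzyl 4-[(2,4-dimethoxy-6-methylbenzoyl)oxy]-2-hydroxy-6-pentylbenzoate, via pentanal hydrazone 8 (not isolated)
Conditions: 7, N2H4·H2O (1.05 equiv per 7), THF, rt, 1 h, 4 Å MS; then 6, Ni(cod)2 (10 mol%), PMe3 (30 mol%), K3PO4 (3.5 equiv), THF, 60 °C
Reagents that add atoms: none
Why: Proposed new method: the N–H hydrazone makes the pentanal carbon a pentyl carbanion equivalent (carbonyl polarity reversal), so two natively electrophilic carbons are joined — the ortho-ester aryl triflate adds oxidatively to zerovalent nickel, the hydrazone binds through nitrogen and is deprotonated, tautomerisation to the diazene and base-triggered loss of N2 give an aryl(pentyl) divalent nickel species that reductively eliminates; the closest known reaction type is the nickel-catalysed Wolff–Kishner-type denitrogenative cross-coupling of aldehyde N–H hydrazones with aryl halides and aryl sulfonates, extended here to a β-hydrogen-bearing aliphatic hydrazone and a depside triflate whose two esters are each flanked by two ortho substituents and so shielded from the nitrogen nucleophile.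

**Step 5**
Reactants: 9 benzyl 4-[(2,4-dimethoxy-6-methylbenzoyl)oxy]-2-hydroxy-6-pentylbenzoate
Product: 10 4-[(2-hydroxy-4-methoxy-6-methylbenzoyl)oxy]-2-hydroxy-6-pentylbenzoic acid (target, achiral)
Conditions: BCl3 (5 equiv), C6HMe5 (3 equiv), CH2Cl2, −78 → 0 °C; then H2O
Reagents that add atoms: none
Why: Chelation-controlled Lewis-acid dealkylation, in which BCl3 held between the depside C=O and the ortho-methoxy oxygen cleaves only that methyl ether (the para-methoxy group has no chelate) and BCl3 held in the ring-B salicylate chelate cleaves the benzyl ester, with pentamethylbenzene trapping the benzyl cation and the doubly ortho-substituted aryl ester left intact.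

**Compound list**
1 | 2,4,6-trihydroxybenzoic acid | OC(=O)c1c(O)cc(O)cc1O | starting material
2 | benzyl 2,4,6-trihydroxybenzoate | O=C(OCc1ccccc1)c1c(O)cc(O)cc1O | intermediate
3 | 2,4-dimethoxy-6-methylbenzoic acid | COc1cc(C)c(C(=O)O)c(OC)c1 | starting material
4 | 2,4-dimethoxy-6-methylbenzoyl chloride (not isolated) | COc1cc(C)c(C(=O)Cl)c(OC)c1 | intermediate
5 | benzyl 4-[(2,4-dimethoxy-6-methylbenzoyl)oxy]-2,6-dihydroxybenzoate | COc1cc(C)c(C(=O)Oc2cc(O)c(C(=O)OCc3ccccc3)c(O)c2)c(OC)c1 | intermediate
6 | benzyl 4-[(2,4-dimethoxy-6-methylbenzoyl)oxy]-2-hydroxy-6-[(trifluoromethanesulfonyl)oxy]benzoate | COc1cc(C)c(C(=O)Oc2cc(O)c(C(=O)OCc3ccccc3)c(OS(=O)(=O)C(F)(F)F)c2)c(OC)c1 | intermediate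
7 | pentanal | CCCCC=O | starting material
8 | pentanal hydrazone, E (not isolated) | CCCC/C=N/N | intermediate
9 | benzyl 4-[(2,4-dimethoxy-6-methylbenzoyl)oxy]-2-hydroxy-6-pentylbenzoate | CCCCCc1cc(OC(=O)c2c(C)cc(OC)cc2OC)cc(O)c1C(=O)OCc1ccccc1 | intermediate
10 | 4-[(2-hydroxy-4-methoxy-6-methylbenzoyl)oxy]-2-hydroxy-6-pentylbenzoic acid | CCCCCc1cc(OC(=O)c2c(C)cc(OC)cc2O)cc(O)c1C(=O)O | target

**Totals**
Total step count: 5. Longest linear sequence: 5 steps (1 → 2 → 5 → 6 → 9 → 10).

**Steps most likely to fail, with fallbacks**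

Step 4 is the riskiest. The aryl(pentyl)nickel intermediate can undergo β-hydride elimination, and the hydrazone or traces of hydrazine can attack the triflate sulfur or an ester. The fallback gives up the hydrazone partner for a conventional alkylborane. It sets out from 6: commercial pent-1-ene is hydroborated with 9-BBN (THF, 0 °C → rt) to give 9-pentyl-9-borabicyclo[3.3.1]nonane F1, which is coupled with 6 in a B-alkyl Suzuki–Miyaura reaction (Pd(dppf)Cl2 5 mol%, K3PO4, THF–DMF, 60 °C). It comes back to the route at 9.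

Step 5 is second. BCl3 might attack the depside ester or give incomplete debenzylation. The fallback changes the protecting-group plan so that the end game is a neutral hydrogenolysis. It sets out from 3:
- BCl3 (CH2Cl2, 0 °C) on this simple acid removes only the methyl ether next to the carboxyl group and gives 2-hydroxy-4-methoxy-6-methylbenzoic acid F2.
- BnBr and K2CO3 in DMF at 60 °C give benzyl 2-(benzyloxy)-4-methoxy-6-methylbenzoate F3.
- KOH in DMSO–H2O at 90 °C cleaves the hindered ester to 2-(benzyloxy)-4-methoxy-6-methylbenzoic acid F4.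
- (COCl)2 with catalytic DMF gives 2-(benzyloxy)-4-methoxy-6-methylbenzoyl chloride F5, which acylates 2 under the step 2 conditions to benzyl 4-{[2-(benzyloxy)-4-methoxy-6-methylbenzoyl]oxy}-2,6-dihydroxybenzoate F6.
- Tf2O and pyridine give benzyl 4-{[2-(benzyloxy)-4-methoxy-6-methylbenzoyl]oxy}-2-hydroxy-6-[(trifluoromethanesulfonyl)oxy]benzoate F7.
- The nickel coupling of step 4 with 8 gives benzyl 4-{[2-(benzyloxy)-4-methoxy-6-methylbenzoyl]oxy}-2-hydroxy-6-pentylbenzoate F8.
- H2 (1 atm) over Pd/C in EtOAc at rt removes both benzyl groups.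

It comes back to the route at 10.

Step 3 is third. Bis-triflation or poor conversion of the doubly chelated diol is possible. The fallback removes the need to differentiate two OH groups by tying one of them and the acid into an acetonide. It sets out from 1:
- Acetone, TFAA and TFA (0 °C → rt) give 5,7-dihydroxy-2,2-dimethyl-4H-1,3-benzodioxin-4-one F9.
- Its only non-chelated 7-OH is acylated with 4 (Et3N, DMAP, CH2Cl2, 0 °C) to 5-hydroxy-2,2-dimethyl-4-oxo-4H-1,3-benzodioxin-7-yl 2,4-dimethoxy-6-methylbenzoate F10.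
- The single remaining OH is triflated (Tf2O, pyridine) to 2,2-dimethyl-4-oxo-5-[(trifluoromethanesulfonyl)oxy]-4H-1,3-benzodioxin-7-yl 2,4-dimethoxy-6-methylbenzoate F11.
- The nickel coupling of step 4 with 8 gives 2,2-dimethyl-4-oxo-5-pentyl-4H-1,3-benzodioxin-7-yl 2,4-dimethoxy-6-methylbenzoate F12.
- BnOLi (from benzyl alcohol and LiN(SiMe3)2, THF, 0 °C) opens the dioxinone to the benzyl salicylate.

It comes back to the route at 9.

**Further compounds**
F1 | step 4 | 9-pentyl-9-borabicyclo[3.3.1]nonane | CCCCCB1C2CCCC1CCC2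
F2 | step 5 | 2-hydroxy-4-methoxy-6-methylbenzoic acid | COc1cc(C)c(C(=O)O)c(O)c1
F3 | step 5 | benzyl 2-(benzyloxy)-4-methoxy-6-methylbenzoate | COc1cc(C)c(C(=O)OCc2ccccc2)c(OCc2ccccc2)c1
F4 | step 5 | 2-(benzyloxy)-4-methoxy-6-methylbenzoic acid | COc1cc(C)c(C(=O)O)c(OCc2ccccc2)c1
F5 | step 5 | 2-(benzyloxy)-4-methoxy-6-methylbenzoyl chloride | COc1cc(C)c(C(=O)Cl)c(OCc2ccccc2)c1
F6 | step 5 | benzyl 4-{[2-(benzyloxy)-4-methoxy-6-methylbenzoyl]oxy}-2,6-dihydroxybenzoate | COc1cc(C)c(C(=O)Oc2cc(O)c(C(=O)OCc3ccccc3)c(O)c2)c(OCc2ccccc2)c1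
F7 | step 5 | benzyl 4-{[2-(benzyloxy)-4-methoxy-6-methylbenzoyl]oxy}-2-hydroxy-6-[(trifluoromethanesulfonyl)oxy]benzoate | COc1cc(C)c(C(=O)Oc2cc(O)c(C(=O)OCc3ccccc3)c(OS(=O)(=O)C(F)(F)F)c2)c(OCc2ccccc2)c1
F8 | step 5 | benzyl 4-{[2-(benzyloxy)-4-methoxy-6-methylbenzoyl]oxy}-2-hydroxy-6-pentylbenzoate | CCCCCc1cc(OC(=O)c2c(C)cc(OC)cc2OCc2ccccc2)cc(O)c1C(=O)OCc1ccccc1
F9 | step 3 | 5,7-dihydroxy-2,2-dimethyl-4H-1,3-benzodioxin-4-one | CC1(C)OC(=O)c2c(O)cc(O)cc2O1
F10 | step 3 | 5-hydroxy-2,2-dimethyl-4-oxo-4H-1,3-benzodioxin-7-yl 2,4-dimethoxy-6-methylbenzoate | COc1cc(C)c(C(=O)Oc2cc(O)c3c(c2)OC(C)(C)OC3=O)c(OC)c1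
F11 | step 3 | 2,2-dimethyl-4-oxo-5-[(trifluoromethanesulfonyl)oxy]-4H-1,3-benzodioxin-7-yl 2,4-dimethoxy-6-methylbenzoate | COc1cc(C)c(C(=O)Oc2cc(OS(=O)(=O)C(F)(F)F)c3c(c2)OC(C)(C)OC3=O)c(OC)c1
F12 | step 3 | 2,2-dimethyl-4-oxo-5-pentyl-4H-1,3-benzodioxin-7-yl 2,4-dimethoxy-6-methylbenzoate | CCCCCc1cc(OC(=O)c2c(C)cc(OC)cc2OC)cc2c1C(=O)OC(C)(C)O2
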